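**Retrosynthetic overview**

- Target ⇐ fluoride desilylation ⇐ Knoevenagel–Doebner on the C6 aldehyde ⇐ C3–CH2OH from a C3 vinyl group (ozonolysis, selective reduction).
- Dioxane ring (the only ring made; both benzene rings are bought) ⇐ intramolecular SNAr of the benzylic alkoxide onto an aryl fluoride para to CHO. No bond to a stereocentre is broken, so the syn open chain gives the trans ring.
- Key C–C bond (ring C2–C3) ⇐ TIPS-vanillin + a (Z)-γ-aryloxyallyl-B(Ipc)2 reagent whose aryloxy group is the fluorobenzaldehyde ring itself. The oxygen-bearing carbon reacts as the nucleophile (α-aryloxy carbanion, an oxyallyl anion), and both stereocentres are set in this step.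
- The allylborane ⇐ s-BuLi deprotonation of the allyl ether of 4-fluoro-3-hydroxybenzaldehyde dimethyl acetal, trapped with (−)-Ipc2BOMe.

Assumption: the target SMILES is read as the trans-(2R,3R)-2,3-dihydro-1,4-benzodioxine with the aryl group on C2, CH2OH on C3 and the (E)-acrylic acid on C6; compounds 1, 6 and 9 are taken as catalogue chemicals.

**Route**

Step 1
Reactants: 1 4-fluoro-3-hydroxybenzaldehyde; 2 allyl bromide
Product: 3 4-fluoro-3-(prop-2-en-1-yloxy)benzaldehyde
Conditions: K2CO3, DMF, rt, 6 h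
Reagents that add atoms: allyl bromide, C=CCBr
Why: Williamson ether synthesis; the phenoxide is alkylated by the allylic bromide far faster at room temperature than it can attack the aryl fluoride of another molecule.

Step 2
Reactants: 3 4-fluoro-3-(prop-2-en-1-yloxy)benzaldehyde; 4 trimethyl orthoformate
Product: 5 4-(dimethoxymethyl)-1-fluoro-2-(prop-2-en-1-yloxy)benzene
Conditions: HC(OMe)3, TsOH·H2O (2 mol %), MeOH, rt, 2 h; Et3N quench
Reagents that add atoms: trimethyl orthoformate, COC(OC)OC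
Why: acid-catalysed acetalisation driven by the orthoformate as water scavenger; the acyclic acetal masks the aldehyde against s-BuLi and is removed later by dilute acid.

Step 3
Reactants: 6 vanillin; 7 chlorotriisopropylsilane
Product: 8 3-methoxy-4-[(triisopropylsilyl)oxy]benzaldehyde
Conditions: TIPSCl, imidazole, DMF, rt, 12 h
Reagents that add atoms: chlorotriisopropylsilane, CC(C)[Si](Cl)(C(C)C)C(C)C
Why: imidazole-promoted O-silylation; the hindered aryl TIPS ether tolerates the borane, NaH, ozone and hot pyridine of the later steps and is removed by fluoride at the end.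

Step 4
Reactants: 5 4-(dimethoxymethyl)-1-fluoro-2-(prop-2-en-1-yloxy)benzene; 8 3-methoxy-4-[(triisopropylsilyl)oxy]benzaldehyde; 9 (−)-B-methoxydiisopinocampheylborane (Ipc groups from (+)-α-pinene)
Product: 15 4-fluoro-3-{[(1R,2R)-1-hydroxy-1-{3-methoxy-4-[(triisopropylsilyl)oxy]phenyl}but-3-en-2-yl]oxy}benzaldehyde, via allyllithium 10 (not isolated), via methoxyborate 11 (not isolated), via allylborane 12 (not isolated), via borinate 13 (not isolated), via acetal alcohol 14 (not isolated)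
Conditions: 5, s-BuLi, THF, −78 °C, 30 min; 9, −78 °C, 1 h; BF3·OEt2, −78 °C; 8, −78 °C, 4 h; HOCH2CH2NH2, Et2O, rt; then 1 M aq. HCl, THF, 0 °C, 20 min
Reagents that add atoms: water, O
Why: Brown-type asymmetric γ-alkoxyallylboration with the future benzo ring as the ether group: kinetic allylic deprotonation of 5 gives the chelated (Z)-aryloxyallyl anion 10, so the oxygen-bearing carbon attacks as a nucleophile, boron takes the terminal carbon, and the (Z)-allylborane 12 adds through a closed chair transition state to the Si face of 8 under control of the (+)-α-pinene-derived Ipc groups, setting the benzylic carbinol (R) and the aryloxy carbon (R) together as the syn pair.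

Step 5
Reactants: 15 4-fluoro-3-{[(1R,2R)-1-hydroxy-1-{3-methoxy-4-[(triisopropylsilyl)oxy]phenyl}but-3-en-2-yl]oxy}benzaldehyde
Product: 16 (2R,3R)-3-ethenyl-2-{3-methoxy-4-[(triisopropylsilyl)oxy]phenyl}-2,3-dihydro-1,4-benzodioxine-6-carbaldehyde
Conditions: NaH (1.2 equiv), THF/DMF 4:1, 0.02 M, 0 °C to rt, 3 h
Reagents that add atoms: none
Why: intramolecular nucleophilic aromatic substitution (SNAr, six-membered closure through a Meisenheimer complex stabilised by the para formyl group); no bond to either stereocentre is broken, so the syn adduct gives the trans-(2R,3R) ring directly, and only one hydroxyl is present, so the ring oxygen cannot be misplaced.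

Step 6
Reactants: 16 (2R,3R)-3-ethenyl-2-{3-methoxy-4-[(triisopropylsilyl)oxy]phenyl}-2,3-dihydro-1,4-benzodioxine-6-carbaldehyde
Product: 19 (2R,3R)-3-(hydroxymethyl)-2-{3-methoxy-4-[(triisopropylsilyl)oxy]phenyl}-2,3-dihydro-1,4-benzodioxine-6-carbaldehyde, via secondary ozonide 17 (not isolated), via dialdehyde 18 (not isolated)
Conditions: O3, CH2Cl2, −78 °C; PPh3, −78 to 0 °C; then EtOH, NaBH4 (0.7 equiv), −78 °C, 1 h; acetone quench
Reagents that add atoms: ozone, [O-][O+]=O
Why: Criegee ozonolysis of the only C=C followed by chemoselective low-temperature borohydride reduction, in which the α-aryloxy aliphatic aldehyde (and the formaldehyde co-product) is reduced far faster than the deactivated p-alkoxybenzaldehyde; the aldehyde next to the stereocentre is reduced cold before it can enolise, so C3 is kept.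

Step 7
Reactants: 19 (2R,3R)-3-(hydroxymethyl)-2-{3-methoxy-4-[(triisopropylsilyl)oxy]phenyl}-2,3-dihydro-1,4-benzodioxine-6-carbaldehyde; 20 malonic acid
Product: 22 (2E)-3-[(2R,3R)-3-(hydroxymethyl)-2-{3-methoxy-4-[(triisopropylsilyl)oxy]phenyl}-2,3-dihydro-1,4-benzodioxin-6-yl]prop-2-enoic acid, via arylidenemalonic acid 21 (not isolated)
Conditions: CH2(CO2H)2 (3 equiv), pyridine, piperidine (0.2 equiv), 85 °C, 4 h; cold 1 M HCl work-up
Reagents that add atoms: malonic acid, OC(=O)CC(=O)O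
Why: Knoevenagel–Doebner condensation with decarboxylation gives the (E)-cinnamic acid directly; the phenol is still silylated, so the amine base cannot open the benzylic aryl ether through a quinone methide.

Step 8
Reactants: 22 (2E)-3-[(2R,3R)-3-(hydroxymethyl)-2-{3-methoxy-4-[(triisopropylsilyl)oxy]phenyl}-2,3-dihydro-1,4-benzodioxin-6-yl]prop-2-enoic acid
Product: 23 (2E)-3-[(2R,3R)-2-(4-hydroxy-3-methoxyphenyl)-3-(hydroxymethyl)-2,3-dihydro-1,4-benzodioxin-6-yl]prop-2-enoic acid
Conditions: TBAF (2.5 equiv), AcOH (2.5 equiv), THF, 0 °C to rt, 1 h; pH 3 citrate work-up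
Reagents that add atoms: none
Why: fluoride-driven desilylation of the aryl silyl ether (strong Si–F bond), buffered with acetic acid so that no free phenoxide is exposed and C2 is not epimerised through a quinone methide.

**Compound list**

1 | 4-fluoro-3-hydroxybenzaldehyde | O=Cc1ccc(F)c(O)c1 | starting material
2 | allyl bromide | C=CCBr | starting material
3 | 4-fluoro-3-(prop-2-en-1-yloxy)benzaldehyde | C=CCOc1cc(C=O)ccc1F | intermediate
4 | trimethyl orthoformate | COC(OC)OC | starting material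
5 | 4-(dimethoxymethyl)-1-fluoro-2-(prop-2-en-1-yloxy)benzene | C=CCOc1cc(C(OC)OC)ccc1F | intermediate
6 | vanillin | COc1cc(C=O)ccc1O | starting material
7 | chlorotriisopropylsilane | CC(C)[Si](Cl)(C(C)C)C(C)C | starting material
8 | 3-methoxy-4-[(triisopropylsilyl)oxy]benzaldehyde | COc1cc(C=O)ccc1O[Si](C(C)C)(C(C)C)C(C)C | intermediate
9 | (−)-B-methoxydiisopinocampheylborane, Ipc from (+)-α-pinene | COB([C@@H]1C[C@@H]2C[C@H]([C@H]1C)C2(C)C)[C@@H]1C[C@@H]2C[C@H]([C@H]1C)C2(C)C | starting material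
10 | lithium (Z)-3-[5-(dimethoxymethyl)-2-fluorophenoxy]prop-2-en-1-ide (in flask) | [Li+].[CH2-]/C=C\Oc1cc(C(OC)OC)ccc1F | intermediate
11 | lithium [(Z)-3-[5-(dimethoxymethyl)-2-fluorophenoxy]prop-2-en-1-yl](methoxy)diisopinocampheylborate (in flask) | [Li+].CO[B-](C/C=C\Oc1cc(C(OC)OC)ccc1F)([C@@H]1C[C@@H]2C[C@H]([C@H]1C)C2(C)C)[C@@H]1C[C@@H]2C[C@H]([C@H]1C)C2(C)C | intermediate
12 | [(Z)-3-[5-(dimethoxymethyl)-2-fluorophenoxy]prop-2-en-1-yl]diisopinocampheylborane (in flask) | B(C/C=C\Oc1cc(C(OC)OC)ccc1F)([C@@H]1C[C@@H]2C[C@H]([C@H]1C)C2(C)C)[C@@H]1C[C@@H]2C[C@H]([C@H]1C)C2(C)C | intermediate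
13 | diisopinocampheylborinate ester of 14 (in flask) | C=C[C@@H](Oc1cc(C(OC)OC)ccc1F)[C@H](OB([C@@H]2C[C@@H]3C[C@H]([C@H]2C)C3(C)C)[C@@H]2C[C@@H]3C[C@H]([C@H]2C)C3(C)C)c1ccc(O[Si](C(C)C)(C(C)C)C(C)C)c(OC)c1 | intermediate
14 | (1R,2R)-2-[5-(dimethoxymethyl)-2-fluorophenoxy]-1-{3-methoxy-4-[(triisopropylsilyl)oxy]phenyl}but-3-en-1-ol (in flask) | C=C[C@@H](Oc1cc(C(OC)OC)ccc1F)[C@H](O)c1ccc(O[Si](C(C)C)(C(C)C)C(C)C)c(OC)c1 | intermediate
15 | 4-fluoro-3-{[(1R,2R)-1-hydroxy-1-{3-methoxy-4-[(triisopropylsilyl)oxy]phenyl}but-3-en-2-yl]oxy}benzaldehyde | C=C[C@@H](Oc1cc(C=O)ccc1F)[C@H](O)c1ccc(O[Si](C(C)C)(C(C)C)C(C)C)c(OC)c1 | intermediate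
16 | (2R,3R)-3-ethenyl-2-{3-methoxy-4-[(triisopropylsilyl)oxy]phenyl}-2,3-dihydro-1,4-benzodioxine-6-carbaldehyde | COc1cc([C@H]2Oc3ccc(C=O)cc3O[C@@H]2C=C)ccc1O[Si](C(C)C)(C(C)C)C(C)C | intermediate
17 | (2R,3S)-2-{3-methoxy-4-[(triisopropylsilyl)oxy]phenyl}-3-(1,2,4-trioxolan-3-yl)-2,3-dihydro-1,4-benzodioxine-6-carbaldehyde, both epimers at the trioxolane carbon, ring centres as in 16 (in flask) | COc1cc([C@H]2Oc3ccc(C=O)cc3O[C@@H]2C4OCOO4)ccc1O[Si](C(C)C)(C(C)C)C(C)C | intermediate
18 | (2S,3R)-3-{3-methoxy-4-[(triisopropylsilyl)oxy]phenyl}-2,3-dihydro-1,4-benzodioxine-2,7-dicarbaldehyde, ring centres as in 16 (in flask) | COc1cc([C@H]2Oc3ccc(C=O)cc3O[C@@H]2C=O)ccc1O[Si](C(C)C)(C(C)C)C(C)C | intermediate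
19 | (2R,3R)-3-(hydroxymethyl)-2-{3-methoxy-4-[(triisopropylsilyl)oxy]phenyl}-2,3-dihydro-1,4-benzodioxine-6-carbaldehyde | COc1cc([C@H]2Oc3ccc(C=O)cc3O[C@@H]2CO)ccc1O[Si](C(C)C)(C(C)C)C(C)C | intermediate
20 | malonic acid | OC(=O)CC(=O)O | starting material
21 | 2-{[(2R,3R)-3-(hydroxymethyl)-2-{3-methoxy-4-[(triisopropylsilyl)oxy]phenyl}-2,3-dihydro-1,4-benzodioxin-6-yl]methylidene}propanedioic acid (in flask) | COc1cc([C@H]2Oc3ccc(C=C(C(=O)O)C(=O)O)cc3O[C@@H]2CO)ccc1O[Si](C(C)C)(C(C)C)C(C)C | intermediate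
22 | (2E)-3-[(2R,3R)-3-(hydroxymethyl)-2-{3-methoxy-4-[(triisopropylsilyl)oxy]phenyl}-2,3-dihydro-1,4-benzodioxin-6-yl]prop-2-enoic acid | COc1cc([C@H]2Oc3ccc(/C=C/C(=O)O)cc3O[C@@H]2CO)ccc1O[Si](C(C)C)(C(C)C)C(C)C | intermediate
23 | (2E)-3-[(2R,3R)-2-(4-hydroxy-3-methoxyphenyl)-3-(hydroxymethyl)-2,3-dihydro-1,4-benzodioxin-6-yl]prop-2-enoic acid | COc1cc([C@H]2Oc3ccc(/C=C/C(=O)O)cc3O[C@@H]2CO)ccc1O | target

**Step count**

Total: 8 steps. Longest linear sequence: 7 steps (1, 2, 4, 5, 6, 7, 8 from compound 1); step 3 is a one-step branch.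

**Three steps most likely to fail**

Step 4 is the largest risk. s-BuLi may metalate the ring next to fluorine (then benzyne) instead of the allylic position, excess BF3·OEt2 may ionise the acetal, and the aryloxyallylborane is less nucleophilic than the usual alkoxy reagents. The fallback sets out from 8 (with 9) and comes back to the route at 16; it keeps the same kind of C–C bond formation but attaches the benzo ring afterwards. Allyl methoxymethyl ether is lithiated (s-BuLi, THF, −78 °C) and carried through 9 and BF3·OEt2 to [(Z)-3-(methoxymethoxy)prop-2-en-1-yl]diisopinocampheylborane F1. F1 adds to 8 to give (1R,2R)-2-(methoxymethoxy)-1-{3-methoxy-4-[(triisopropylsilyl)oxy]phenyl}but-3-en-1-ol F2. The benzylic alkoxide of F2 (NaH, DMF, 0 °C) displaces the fluoride of 3-bromo-4-fluorobenzaldehyde to give 3-bromo-4-{[(1R,2R)-2-(methoxymethoxy)-1-{3-methoxy-4-[(triisopropylsilyl)oxy]phenyl}but-3-en-1-yl]oxy}benzaldehyde F3. HCl (cat.) in MeOH removes the methoxymethyl group to give 3-bromo-4-{[(1R,2R)-2-hydroxy-1-{3-methoxy-4-[(triisopropylsilyl)oxy]phenyl}but-3-en-1-yl]oxy}benzaldehyde F4. CuI, 1,10-phenanthroline and Cs2CO3 in toluene at 110 °C then close the dioxane ring by intramolecular Ullmann etherification to give 16.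

Step 5 can fail through alkoxide–aldehyde side reactions (hemiacetal formation, hydride transfer), loss of the silyl group or a slow closure. The fallback sets out from 15 and comes back at 16; it reverses the roles in the ring-closing C–O bond. Acetohydroxamic acid with K2CO3 in DMSO at 70 °C acts as a hydroxide surrogate and replaces the activated fluoride by OH, giving 4-hydroxy-3-{[(1R,2R)-1-hydroxy-1-{3-methoxy-4-[(triisopropylsilyl)oxy]phenyl}but-3-en-2-yl]oxy}benzaldehyde F5. BF3·OEt2 (0.2 equiv) in CH2Cl2 at −20 °C ionises the p-silyloxybenzylic alcohol, and the neighbouring phenol traps the cation. The fixed C3 centre then steers the closure to the more stable trans ring, which is 16.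

Step 6 can fail by over-reduction of the aromatic aldehyde, or by enolisation and β-elimination of dialdehyde 18 before it is reduced. The fallback sets out from 16 and comes back at 19; it gives up selective reduction in favour of selective oxidation. The same ozonolysis through 17 and 18 is followed by NaBH4 in excess (EtOH, −78 to 0 °C), which reduces both aldehydes to [(2R,3R)-3-{3-methoxy-4-[(triisopropylsilyl)oxy]phenyl}-2,3-dihydro-1,4-benzodioxine-2,7-diyl]dimethanol F6. MnO2 in CH2Cl2 at rt then oxidises only the benzylic alcohol and gives 19.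

**Further compounds**

F1 | step 4 | [(Z)-3-(methoxymethoxy)prop-2-en-1-yl]diisopinocampheylborane | COCO/C=C\CB([C@@H]1C[C@@H]2C[C@H]([C@H]1C)C2(C)C)[C@@H]1C[C@@H]2C[C@H]([C@H]1C)C2(C)C
F2 | step 4 | (1R,2R)-2-(methoxymethoxy)-1-{3-methoxy-4-[(triisopropylsilyl)oxy]phenyl}but-3-en-1-ol | C=C[C@@H](OCOC)[C@H](O)c1ccc(O[Si](C(C)C)(C(C)C)C(C)C)c(OC)c1
F3 | step 4 | 3-bromo-4-{[(1R,2R)-2-(methoxymethoxy)-1-{3-methoxy-4-[(triisopropylsilyl)oxy]phenyl}but-3-en-1-yl]oxy}benzaldehyde | C=C[C@@H](OCOC)[C@H](Oc1ccc(C=O)cc1Br)c1ccc(O[Si](C(C)C)(C(C)C)C(C)C)c(OC)c1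
F4 | step 4 | 3-bromo-4-{[(1R,2R)-2-hydroxy-1-{3-methoxy-4-[(triisopropylsilyl)oxy]phenyl}but-3-en-1-yl]oxy}benzaldehyde | C=C[C@@H](O)[C@H](Oc1ccc(C=O)cc1Br)c1ccc(O[Si](C(C)C)(C(C)C)C(C)C)c(OC)c1
F5 | step 5 | 4-hydroxy-3-{[(1R,2R)-1-hydroxy-1-{3-methoxy-4-[(triisopropylsilyl)oxy]phenyl}but-3-en-2-yl]oxy}benzaldehyde | C=C[C@@H](Oc1cc(C=O)ccc1O)[C@H](O)c1ccc(O[Si](C(C)C)(C(C)C)C(C)C)c(OC)c1
F6 | step 6 | [(2R,3R)-3-{3-methoxy-4-[(triisopropylsilyl)oxy]phenyl}-2,3-dihydro-1,4-benzodioxine-2,7-diyl]dimethanol | COc1cc([C@H]2Oc3ccc(CO)cc3O[C@@H]2CO)ccc1O[Si](C(C)C)(C(C)C)C(C)C
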